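**Retrosynthetic overview**
- The target comes from desilylation of its C6 silyl ether. The C7–O ester bond and the C7 quaternary centre are made together by anodic acyloxylation of a silyl trienol ether with the free aryl acid, anti to the C6 silyloxy group.
- The silyl trienol ether comes from C7 methylation and enol silylation of a bicyclic 1H-isochromen-8-one.
- The pyran ring (second ring, formed last) comes from singlet-oxygen ene oxidation of a 2-methylcyclohexenylidene enone to a 2-methylene trienedione, which closes by O–C1 bond formation.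
- The dienone comes from enynyl-lithium addition to a 5-silyloxy-2-methylcyclohexenone followed by a Meyer–Schuster shift.
- The carbocycle (first ring) and the C6 stereocentre are bought as (S)-carvone; the isopropenyl group becomes OAc by ozonolysis/Criegee rearrangement with retention.

Assumption: (E)-pent-3-en-1-yne and 4-hydroxy-2-methoxy-6-methylbenzoic acid are taken as catalogue compounds.

**Step 1**
Reactants: 1 (S)-(+)-carvone
Product: 4 (1S)-4-methyl-5-oxocyclohex-3-en-1-yl acetate, via methoxy hydroperoxide 2 (not isolated), via Criegee peracetate 3 (not isolated)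
Conditions: O3 (1.0 equiv, Sudan red end-point), CH2Cl2/MeOH 5:1, −78 °C; then Ac2O, Et3N, DMAP (cat.), −78 °C → rt
Reagents that add atoms: ozone, O=[O+][O-]; methanol, CO
Why: Selective ozonolysis of the electron-rich isopropenyl group in methanol gives the methoxy hydroperoxide, whose peracetate undergoes Criegee rearrangement; the ring carbon migrates to oxygen with retention, so the carvone stereocentre becomes the future C6–O centre unchanged.

**Step 2**
Reactants: 4 (1S)-4-methyl-5-oxocyclohex-3-en-1-yl acetate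
Product: 5 (5S)-5-hydroxy-2-methylcyclohex-2-en-1-one
Conditions: K2CO3 (0.2 equiv), MeOH, 0 °C
Reagents that add atoms: none
Why: Base-catalysed transesterification removes the acetate at 0 °C, faster than E1cB loss of the β-oxygen; the stereocentre is not involved.

**Step 3**
Reactants: 5 (5S)-5-hydroxy-2-methylcyclohex-2-en-1-one
Product: 6 (5S)-5-{[tert-butyl(dimethyl)silyl]oxy}-2-methylcyclohex-2-en-1-one
Conditions: TBSCl, imidazole, DMF, rt
Reagents that add atoms: tert-butyldimethylsilyl chloride, CC(C)(C)[Si](C)(C)Cl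
Why: Standard silylation of a secondary alcohol; the silyl ether is a poor leaving group and survives the later organolithium, enolate and oxidation steps.

**Step 4**
Reactants: 6 (5S)-5-{[tert-butyl(dimethyl)silyl]oxy}-2-methylcyclohex-2-en-1-one; 7 (3E)-pent-3-en-1-yne
Product: 9 (1RS,5S)-5-{[tert-butyl(dimethyl)silyl]oxy}-2-methyl-1-[(3E)-pent-3-en-1-yn-1-yl]cyclohex-2-en-1-ol, via lithium acetylide 8 (not isolated)
Conditions: 7 (1.3 equiv), n-BuLi (1.25 equiv), THF, −78 °C; then 6, −78 → −40 °C; H2O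
Reagents that add atoms: none
Why: Lithium acetylides add 1,2 to enones with little enolisation; the carbinol epimers are carried on together because this centre becomes sp2 in step 5.

**Step 5**
Reactants: 9 (1RS,5S)-5-{[tert-butyl(dimethyl)silyl]oxy}-2-methyl-1-[(3E)-pent-3-en-1-yn-1-yl]cyclohex-2-en-1-ol
Product: 10 (3E)-1-[(5S)-5-{[tert-butyl(dimethyl)silyl]oxy}-2-methylcyclohex-2-en-1-ylidene]pent-3-en-2-one
Conditions: MoO2(acac)2 (1 mol%), Ph3PAuCl (1 mol%), AgOTf (1 mol%), toluene, rt
Reagents that add atoms: none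
Why: Meyer–Schuster rearrangement (1,3-hydroxyl shift of the tertiary propargylic alcohol, then tautomerisation) gives the exocyclic enone as an alkene-isomer mixture; the geometry does not matter for step 6 and the C5 stereocentre is remote.

**Step 6**
Reactants: 10 (3E)-1-[(5S)-5-{[tert-butyl(dimethyl)silyl]oxy}-2-methylcyclohex-2-en-1-ylidene]pent-3-en-2-one
Product: 14 (6R)-6-{[tert-butyl(dimethyl)silyl]oxy}-3-[(1E)-prop-1-en-1-yl]-1,5,6,7-tetrahydro-8H-isochromen-8-one, via allylic hydroperoxide 11 (not isolated), via allylic peracetate 12 (not isolated), via trienedione 13 (not isolated)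
Conditions: O2, tetraphenylporphyrin (1 mol%), white LED (>450 nm), CH2Cl2, −20 °C; then Ac2O, Et3N, DMAP (10 mol%), 0 °C; then DABCO (20 mol%), rt
Reagents that add atoms: dioxygen, O=O
Why: Schenck ene reaction of singlet oxygen at the ring alkene abstracts hydrogen from the vinylic methyl geminal to the bulky alkylidene branch (as in α-pinene → pinocarveyl hydroperoxide); Kornblum–DeLaMare dehydration of the peracetate gives the 2-methylene ketone, and amine conjugate addition followed by O-alkylation by the dienolate oxygen (or direct oxa-6π closure of the Z isomer) forms the pyran without touching C6.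

**Step 7**
Reactants: 14 (6R)-6-{[tert-butyl(dimethyl)silyl]oxy}-3-[(1E)-prop-1-en-1-yl]-1,5,6,7-tetrahydro-8H-isochromen-8-one
Product: 15 (6R,7RS)-6-{[tert-butyl(dimethyl)silyl]oxy}-7-methyl-3-[(1E)-prop-1-en-1-yl]-1,5,6,7-tetrahydro-8H-isochromen-8-one
Conditions: LiN(i-Pr)2 (1.1 equiv), THF, −78 °C; MeI (1.5 equiv), −78 → −40 °C
Reagents that add atoms: iodomethane, CI
Why: Kinetic α′-deprotonation of the vinylogous ester (Stork–Danheiser-type alkylation) and methylation at C7, mainly trans to the silyloxy group; the C7 configuration is irrelevant because it is planarised in step 8.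

**Step 8**
Reactants: 15 (6R,7RS)-6-{[tert-butyl(dimethyl)silyl]oxy}-7-methyl-3-[(1E)-prop-1-en-1-yl]-1,5,6,7-tetrahydro-8H-isochromen-8-one
Product: 16 (6R)-6,8-bis{[tert-butyl(dimethyl)silyl]oxy}-7-methyl-3-[(1E)-prop-1-en-1-yl]-5,6-dihydro-1H-isochromene
Conditions: LiN(i-Pr)2 (1.2 equiv), THF, −78 °C; TBSOTf (1.3 equiv), −78 °C; Et3N-buffered work-up
Reagents that add atoms: tert-butyldimethylsilyl trifluoromethanesulfonate, CC(C)(C)[Si](C)(C)OS(=O)(=O)C(F)(F)F
Why: A second kinetic α′-deprotonation and O-silylation gives the tetrasubstituted silyl enol ether, so the oxidation in step 9 is regiodefined at C7; C6 is unchanged.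

**Step 9**
Reactants: 16 (6R)-6,8-bis{[tert-butyl(dimethyl)silyl]oxy}-7-methyl-3-[(1E)-prop-1-en-1-yl]-5,6-dihydro-1H-isochromene; 17 4-hydroxy-2-methoxy-6-methylbenzoic acid
Product: 18 (6R,7S)-6-{[tert-butyl(dimethyl)silyl]oxy}-7-methyl-8-oxo-3-[(1E)-prop-1-en-1-yl]-5,6,7,8-tetrahydro-1H-isochromen-7-yl 4-hydroxy-2-methoxy-6-methylbenzoate
Conditions: undivided cell, reticulated vitreous carbon anode, platinum cathode, controlled potential +0.8 V vs Ag/AgCl (ca. 2.1 F/mol), 17 (3 equiv), DBU (1 equiv), Bu4NPF6 (0.1 M), CH2Cl2/MeCN 1:1, −20 °C; aqueous NaHCO3 work-up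
Reagents that add atoms: none
Why: Proposed new method: anodic one-electron oxidation of the very electron-rich silyl trienol ether (estimated to oxidise well below the neutral phenol, the arene and the carboxylate, which is kept as its acid-buffered salt so no phenoxide forms) gives a delocalised radical cation; the carboxylate adds at C7, the terminus with the largest HOMO coefficient, anti to the C6 silyloxy group held pseudoaxial by allylic strain with the C7 methyl, which sets the 7S centre trans to C6–O; a second oxidation gives a silyloxy-stabilised pyrylium-like cation that loses the silyl group to restore the conjugated ketone, while protons are reduced to H2 at the cathode. The closest known reaction types are anodic α-acetoxylation and α-methoxylation of enol acetates and silyl enol ethers, and iodide-mediated electrochemical α-acyloxylation of ketones with carboxylic acids.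

**Step 10**
Reactants: 18 (6R,7S)-6-{[tert-butyl(dimethyl)silyl]oxy}-7-methyl-8-oxo-3-[(1E)-prop-1-en-1-yl]-5,6,7,8-tetrahydro-1H-isochromen-7-yl 4-hydroxy-2-methoxy-6-methylbenzoate
Product: 19 (6R,7S)-6-hydroxy-7-methyl-8-oxo-3-[(1E)-prop-1-en-1-yl]-5,6,7,8-tetrahydro-1H-isochromen-7-yl 4-hydroxy-2-methoxy-6-methylbenzoate
Conditions: HF·pyridine, pyridine, THF, 0 °C → rt
Reagents that add atoms: none
Why: Buffered acidic fluoride cleaves the secondary silyl ether without the base-induced acyl migration or retro-aldol that the β-hydroxy ketone could suffer; both stereocentres are untouched.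

**Compound list**
1 | (S)-(+)-carvone, (5S)-2-methyl-5-(prop-1-en-2-yl)cyclohex-2-en-1-one | CC1=CC[C@@H](CC1=O)C(C)=C | starting material
2 | (5S)-5-(1-hydroperoxy-1-methoxyethyl)-2-methylcyclohex-2-en-1-one (epimers at the peroxy carbon) | CC1=CC[C@@H](CC1=O)C(C)(OC)OO | intermediate
3 | (5S)-5-[1-(acetylperoxy)-1-methoxyethyl]-2-methylcyclohex-2-en-1-one | CC1=CC[C@@H](CC1=O)C(C)(OC)OOC(C)=O | intermediate
4 | (1S)-4-methyl-5-oxocyclohex-3-en-1-yl acetate | CC1=CC[C@@H](CC1=O)OC(C)=O | intermediate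
5 | (5S)-5-hydroxy-2-methylcyclohex-2-en-1-one | CC1=CC[C@@H](CC1=O)O | intermediate
6 | (5S)-5-{[tert-butyl(dimethyl)silyl]oxy}-2-methylcyclohex-2-en-1-one | CC1=CC[C@@H](CC1=O)O[Si](C)(C)C(C)(C)C | intermediate
7 | (3E)-pent-3-en-1-yne | C#C/C=C/C | starting material
8 | lithium (3E)-pent-3-en-1-yn-1-ide | [Li]C#C/C=C/C | intermediate
9 | (1RS,5S)-5-{[tert-butyl(dimethyl)silyl]oxy}-2-methyl-1-[(3E)-pent-3-en-1-yn-1-yl]cyclohex-2-en-1-ol | CC1=CC[C@@H](CC1(O)C#C/C=C/C)O[Si](C)(C)C(C)(C)C | intermediate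
10 | (3E)-1-[(5S)-5-{[tert-butyl(dimethyl)silyl]oxy}-2-methylcyclohex-2-en-1-ylidene]pent-3-en-2-one (isomer mixture at the exocyclic alkene) | CC1=CC[C@@H](CC1=CC(=O)/C=C/C)O[Si](C)(C)C(C)(C)C | intermediate
11 | (3E)-1-[(5R)-5-{[tert-butyl(dimethyl)silyl]oxy}-3-hydroperoxy-2-methylidenecyclohexylidene]pent-3-en-2-one (epimers at the peroxy carbon) | C=C1C(OO)C[C@@H](CC1=CC(=O)/C=C/C)O[Si](C)(C)C(C)(C)C | intermediate
12 | (3E)-1-[(5R)-3-(acetylperoxy)-5-{[tert-butyl(dimethyl)silyl]oxy}-2-methylidenecyclohexylidene]pent-3-en-2-one | C=C1C(OOC(C)=O)C[C@@H](CC1=CC(=O)/C=C/C)O[Si](C)(C)C(C)(C)C | intermediate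
13 | (3E)-1-[(5R)-5-{[tert-butyl(dimethyl)silyl]oxy}-2-methylidene-3-oxocyclohexylidene]pent-3-en-2-one | C=C1C(=O)C[C@@H](CC1=CC(=O)/C=C/C)O[Si](C)(C)C(C)(C)C | intermediate
14 | (6R)-6-{[tert-butyl(dimethyl)silyl]oxy}-3-[(1E)-prop-1-en-1-yl]-1,5,6,7-tetrahydro-8H-isochromen-8-one | C/C=C/C1=CC2=C(CO1)C(=O)C[C@H](O[Si](C)(C)C(C)(C)C)C2 | intermediate
15 | (6R,7RS)-6-{[tert-butyl(dimethyl)silyl]oxy}-7-methyl-3-[(1E)-prop-1-en-1-yl]-1,5,6,7-tetrahydro-8H-isochromen-8-one (C7 epimers, trans major) | C/C=C/C1=CC2=C(CO1)C(=O)C(C)[C@H](O[Si](C)(C)C(C)(C)C)C2 | intermediate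
16 | (6R)-6,8-bis{[tert-butyl(dimethyl)silyl]oxy}-7-methyl-3-[(1E)-prop-1-en-1-yl]-5,6-dihydro-1H-isochromene | C/C=C/C1=CC2=C(CO1)C(O[Si](C)(C)C(C)(C)C)=C(C)[C@H](O[Si](C)(C)C(C)(C)C)C2 | intermediate
17 | 4-hydroxy-2-methoxy-6-methylbenzoic acid | COc1cc(O)cc(C)c1C(=O)O | starting material
18 | (6R,7S)-6-{[tert-butyl(dimethyl)silyl]oxy}-7-methyl-8-oxo-3-[(1E)-prop-1-en-1-yl]-5,6,7,8-tetrahydro-1H-isochromen-7-yl 4-hydroxy-2-methoxy-6-methylbenzoate | C/C=C/C1=CC2=C(CO1)C(=O)[C@@](C)(OC(=O)c1c(C)cc(O)cc1OC)[C@H](O[Si](C)(C)C(C)(C)C)C2 | intermediate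
19 | (6R,7S)-6-hydroxy-7-methyl-8-oxo-3-[(1E)-prop-1-en-1-yl]-5,6,7,8-tetrahydro-1H-isochromen-7-yl 4-hydroxy-2-methoxy-6-methylbenzoate | C/C=C/C1=CC2=C(CO1)C(=O)[C@@](C)(OC(=O)c1c(C)cc(O)cc1OC)[C@H](O)C2 | target

**Step count and risks**
Total step count: 10. Longest linear sequence: 10 steps (1 → 19); 7 and 17 are bought.

The three steps most likely to fail:

Step 9 (the proposed anodic acyloxylation). The carboxylate could add at C4 instead of C7, the silyl enol ether could be protodesilylated, or the free phenol could be oxidised. The fallback uses known chemistry, sets out from 15 and 17 and returns at 19. The potassium enolate of 15 (KN(SiMe3)2, THF, −78 °C) is hydroxylated with 2-(phenylsulfonyl)-3-phenyloxaziridine anti to the silyloxy group to give the tertiary ketol F6. Acid 17 is bis-silylated (TBSCl, imidazole) to the silyl ester silyl ether F7, the silyl ester is cleaved (K2CO3, MeOH/H2O) to the phenol-protected acid F8, and oxalyl chloride with catalytic DMF gives the acid chloride F9. Acylation of F6 with F9 (Et3N, DMAP, CH2Cl2, 40 °C) gives the bis-silyl ester F10, and HF·pyridine removes both silyl groups to give 19.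

Step 6 (photooxygenation cascade). The ene reaction could instead abstract a ring hydrogen at C7 and give the tertiary hydroperoxide, and the 2-methylene trienedione could oligomerise before it cyclises. The fallback sets out from 9 and returns at 14. Catalytic SeO2 with t-BuOOH hydroxylates the vinylic methyl, the only allylic C–H position on the more substituted alkene carbon, to give the diol F3. Selective acetylation of the primary alcohol (AcCl, 2,4,6-collidine, −78 °C) gives the monoacetate F4. Babler–Dauben oxidative transposition with C5H5NH[CrO3Cl] (pyridinium chlorochromate) gives the acetoxymethyl ynenone F5. K2CO3 in MeOH removes the acetate and the freed alcohol closes by 6-endo oxa-Michael addition to the ynenone to give 14.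

Step 5 (Meyer–Schuster shift). The doubly activated tertiary alcohol could undergo allylic transposition, Rupe dehydration or Nazarov cyclisation of the divinyl ketone. The fallback sets out from 9 and returns at 10. Acetylation (Ac2O, Et3N, DMAP) gives the tertiary propargylic acetate F1; AgBF4-catalysed Saucy–Marbet [3,3] acyloxy shift gives the allenyl acetate F2; methanolysis (K2CO3, MeOH, 0 °C) releases dienone 10.

**Further compounds**
F1 | step 5 | (1RS,5S)-5-{[tert-butyl(dimethyl)silyl]oxy}-2-methyl-1-[(3E)-pent-3-en-1-yn-1-yl]cyclohex-2-en-1-yl acetate | CC1=CC[C@@H](CC1(OC(C)=O)C#C/C=C/C)O[Si](C)(C)C(C)(C)C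
F2 | step 5 | (3E)-1-[(5S)-5-{[tert-butyl(dimethyl)silyl]oxy}-2-methylcyclohex-2-en-1-ylidene]penta-1,3-dien-2-yl acetate | CC1=CC[C@@H](CC1=C=C(OC(C)=O)/C=C/C)O[Si](C)(C)C(C)(C)C
F3 | step 6 | (1RS,5S)-5-{[tert-butyl(dimethyl)silyl]oxy}-2-(hydroxymethyl)-1-[(3E)-pent-3-en-1-yn-1-yl]cyclohex-2-en-1-ol | OCC1=CC[C@@H](CC1(O)C#C/C=C/C)O[Si](C)(C)C(C)(C)C
F4 | step 6 | [(4S,6RS)-4-{[tert-butyl(dimethyl)silyl]oxy}-6-hydroxy-6-[(3E)-pent-3-en-1-yn-1-yl]cyclohex-1-en-1-yl]methyl acetate | CC(=O)OCC1=CC[C@@H](CC1(O)C#C/C=C/C)O[Si](C)(C)C(C)(C)C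
F5 | step 6 | [(4R)-4-{[tert-butyl(dimethyl)silyl]oxy}-6-oxo-2-[(3E)-pent-3-en-1-yn-1-yl]cyclohex-1-en-1-yl]methyl acetate | CC(=O)OCC1=C(C#C/C=C/C)C[C@@H](O[Si](C)(C)C(C)(C)C)CC1=O
F6 | step 9 | (6R,7S)-6-{[tert-butyl(dimethyl)silyl]oxy}-7-hydroxy-7-methyl-3-[(1E)-prop-1-en-1-yl]-1,5,6,7-tetrahydro-8H-isochromen-8-one | C/C=C/C1=CC2=C(CO1)C(=O)[C@@](C)(O)[C@H](O[Si](C)(C)C(C)(C)C)C2
F7 | step 9 | tert-butyl(dimethyl)silyl 4-{[tert-butyl(dimethyl)silyl]oxy}-2-methoxy-6-methylbenzoate | COc1cc(O[Si](C)(C)C(C)(C)C)cc(C)c1C(=O)O[Si](C)(C)C(C)(C)C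
F8 | step 9 | 4-{[tert-butyl(dimethyl)silyl]oxy}-2-methoxy-6-methylbenzoic acid | COc1cc(O[Si](C)(C)C(C)(C)C)cc(C)c1C(=O)O
F9 | step 9 | 4-{[tert-butyl(dimethyl)silyl]oxy}-2-methoxy-6-methylbenzoyl chloride | COc1cc(O[Si](C)(C)C(C)(C)C)cc(C)c1C(Cl)=O
F10 | step 9 | (6R,7S)-6-{[tert-butyl(dimethyl)silyl]oxy}-7-methyl-8-oxo-3-[(1E)-prop-1-en-1-yl]-5,6,7,8-tetrahydro-1H-isochromen-7-yl 4-{[tert-butyl(dimethyl)silyl]oxy}-2-methoxy-6-methylbenzoate | C/C=C/C1=CC2=C(CO1)C(=O)[C@@](C)(OC(=O)c1c(C)cc(O[Si](C)(C)C(C)(C)C)cc1OC)[C@H](O[Si](C)(C)C(C)(C)C)C2
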